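## Retrosynthetic overview

1. C40 = C15 + C10 + C15: both C11=C12 bonds come from one double Wittig reaction of a hydroxy C15 phosphonium salt with the C10 trienedial, giving the C2-symmetric 4,4'-diol; the 4'-ketone is made last by mono-oxidation of that diol.
2. The C15 salt comes from a C15 keto ester by LiAlH4 reduction (sets C4) and PPh3·HBr.
3. Ring formation (one event, serving both rings): a proton-initiated cation–olefin cyclisation of an acyclic 4-hydroxy ψ-end (C1 cation onto C5=C6, as in lycopene cyclisation), terminated by a 1,2-hydride shift from C4 to C5. This gives the 4-oxo-5,6-dihydro ring directly and relays the carbinol configuration to C6.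
4. The acyclic (S)-carbinol comes from a catalytic asymmetric isopentenylzinc addition to a C10 aldehyde ester, itself made from prenal and a C5 phosphonate, then SeO2.
5. Ring order: the six-membered ring is closed once, at the C15 stage; after hydride reduction it serves as both ring A and ring B of the diol, and ring B is re-oxidised at the end.

**Assumption:** CNP0107241.1 is taken exactly as the SMILES gives it, i.e. all-E (4S,5S,6S,5'S,6'S)-4-hydroxy-5,6,5',6'-tetrahydro-β,β-caroten-4'-one; ring positions carry carotenoid numbers (C1 gem-dimethyl, C4 oxygen, C5 methyl, C6 side chain).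

## Route

Step 1
Reactants: 1 3-methylbut-2-enal; 2 ethyl (2E)-4-(diethoxyphosphoryl)-3-methylbut-2-enoate
Product: 4 ethyl (2E,4E)-3,7-dimethylocta-2,4,6-trienoate, via lithiated phosphonate 3 (not isolated)
Conditions: LiN(SiMe3)2, THF/DMPU, −78 → 0 °C
Reagents that add atoms: none
Why: Horner–Wadsworth–Emmons olefination of an enal with the vinylogous phosphonate anion gives the new (4E) bond and keeps the (2E) crotonate geometry (minor 2Z isomer removed by chromatography).

Step 2
Reactants: 4 ethyl (2E,4E)-3,7-dimethylocta-2,4,6-trienoate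
Product: 5 ethyl (2E,4E,6E)-3,7-dimethyl-8-oxoocta-2,4,6-trienoate
Conditions: SeO2 (1.1 equiv), 1,4-dioxane/H2O, 80 °C
Reagents that add atoms: selenium dioxide, O=[Se]=O
Why: SeO2 allylic oxidation (ene reaction then [2,3]-shift) attacks the most electron-rich isopropylidene terminus and selects its (E)-methyl, giving the (6E)-enal.

Step 3
Reactants: 5 ethyl (2E,4E,6E)-3,7-dimethyl-8-oxoocta-2,4,6-trienoate; 6 4-bromo-2-methylbut-1-ene
Product: 9 ethyl (2E,4E,6E,8S)-8-hydroxy-3,7,11-trimethyldodeca-2,4,6,11-tetraenoate, via Grignard reagent 7 (not isolated), via dialkylzinc 8 (not isolated)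
Conditions: Mg, Et2O; ZnCl2 (0.5 equiv), 1,4-dioxane, filter; Ti(OiPr)4 (0.6 equiv), (1R,2R)-N,N'-bis(trifluoromethylsulfonyl)cyclohexane-1,2-diamine (8 mol%), toluene, −20 °C; aq. NH4Cl
Reagents that add atoms: none
Why: Ti(OiPr)4/bis-triflamide-catalysed enantioselective dialkylzinc addition is aldehyde-selective (ester untouched), and the (1R,2R) ligand directs Si-face attack on the α-methyl enal to set the (8S) carbinol (carotenoid C4).

Step 4
Reactants: 9 ethyl (2E,4E,6E,8S)-8-hydroxy-3,7,11-trimethyldodeca-2,4,6,11-tetraenoate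
Product: 11 ethyl (2E,4E)-3-methyl-5-[(1S,6S)-2,2,6-trimethyl-5-oxocyclohexyl]penta-2,4-dienoate, via cis-keto ester 10 (not isolated)
Conditions: SnCl4 (2.2 equiv), CH2Cl2, −78 → −20 °C; aq. NaHCO3; then pTsOH·H2O (10 mol%), CH2Cl2, 25 °C
Reagents that add atoms: none
Why: Proposed new method: SnCl4 bound to the C8 hydroxyl turns the substrate into its own Lewis-acid-assisted Brønsted acid, which protonates the isopropenyl group to the same tertiary C1 cation that lycopene cyclase generates; the SnCl4-complexed (deactivated) trienoate attacks through C6 in a chair in which the tin-bound oxygen is equatorial and the C8–H bond axial, and that hydride then migrates from the tin alkoxide carbon to the C5 cation on the face anti to the new C1–C6 bond (semipinacol), so (8S) is relayed to (6S) and the initially cis C5 methyl is equilibrated by acid to the trans (5S) epimer, which relieves a syn-diaxial methyl/methyl clash; the closest known reaction types are SnCl4–phenol-promoted proton-initiated polyene cyclisation, the pseudoionone-to-ionone cyclisation and pinacol-terminated cation–olefin cyclisation.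

Step 5
Reactants: 11 ethyl (2E,4E)-3-methyl-5-[(1S,6S)-2,2,6-trimethyl-5-oxocyclohexyl]penta-2,4-dienoate
Product: 12 (2E,4E)-5-[(1S,5S,6S)-5-hydroxy-2,2,6-trimethylcyclohexyl]-3-methylpenta-2,4-dien-1-ol
Conditions: LiAlH4, Et2O, −40 → 0 °C
Reagents that add atoms: none
Why: LiAlH4 reduces the dienoate 1,2 to the allylic alcohol and attacks the conformationally locked trans-ketone axially, past the equatorial C5 methyl, giving the equatorial (4S) alcohol of the all-equatorial ring (minor axial epimer removed by chromatography).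

Step 6
Reactants: 12 (2E,4E)-5-[(1S,5S,6S)-5-hydroxy-2,2,6-trimethylcyclohexyl]-3-methylpenta-2,4-dien-1-ol
Product: 13 [(2E,4E)-5-[(1S,5S,6S)-5-hydroxy-2,2,6-trimethylcyclohexyl]-3-methylpenta-2,4-dien-1-yl]triphenylphosphonium bromide
Conditions: PPh3·HBr, MeOH, 25 °C
Reagents that add atoms: triphenylphosphine hydrobromide, [Br-].c1ccccc1[PH+](c1ccccc1)c1ccccc1
Why: The dienylic primary alcohol ionises to a pentadienyl cation that PPh3 captures at the unhindered terminus (allylic phosphonium salt formation, as for C15 Wittig salts), while the unactivated ring alcohol and all stereocentres are untouched; the salt is recrystallised.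

Step 7
Reactants: 13 [(2E,4E)-5-[(1S,5S,6S)-5-hydroxy-2,2,6-trimethylcyclohexyl]-3-methylpenta-2,4-dien-1-yl]triphenylphosphonium bromide; 14 (2E,4E,6E)-2,7-dimethylocta-2,4,6-trienedial
Product: 18 (4S,5S,6S,4'S,5'S,6'S)-5,6,5',6'-tetrahydro-β,β-carotene-4,4'-diol, via ylide 15 (not isolated), via C25 hydroxy aldehyde 16 (not isolated), via 11Z diol 17 (not isolated)
Conditions: 13 (2.3 equiv), 1,2-epoxybutane, EtOH, 80 °C, argon, dark; then heptane, 90 °C
Reagents that add atoms: none
Why: Double Wittig olefination of the symmetrical C10 dialdehyde with the semistabilised C15 ylide under neutral epoxide conditions (HBr scavenged by 1,2-epoxybutane) tolerates the free hydroxyls; the C25 mono-adduct reacts on with the excess ylide, the Z isomers at the two new C11=C12 bonds isomerise thermally to all-E, and no stereocentre is touched.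

Step 8
Reactants: 18 (4S,5S,6S,4'S,5'S,6'S)-5,6,5',6'-tetrahydro-β,β-carotene-4,4'-diol
Product: 19 (4S,5S,6S,5'S,6'S)-4-hydroxy-5,6,5',6'-tetrahydro-β,β-caroten-4'-one
Conditions: Dess–Martin periodinane (0.6 equiv), NaHCO3, CH2Cl2, 0 °C, argon, dark; chromatography, recovered 18 resubmitted
Reagents that add atoms: none
Why: Dess–Martin oxidation of a secondary alcohol; the two hydroxyls of the C2-symmetric diol are identical and remote from each other, so sub-stoichiometric oxidant gives the mono-ketone as the main converted product (statistically about 40% per pass with little double oxidation), buffered conditions spare the polyene, and no stereocentre changes because C5' next to the new ketone is already the favoured trans epimer.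

## Compound list

1 | 3-methylbut-2-enal | CC(C)=CC=O | starting material
2 | ethyl (2E)-4-(diethoxyphosphoryl)-3-methylbut-2-enoate | CCOC(=O)/C=C(C)/CP(=O)(OCC)OCC | starting material
3 | lithium salt of the C4 carbanion of 2 | [Li+].CCOC(=O)/C=C(C)/[CH-]P(=O)(OCC)OCC | intermediate
4 | ethyl (2E,4E)-3,7-dimethylocta-2,4,6-trienoate | CCOC(=O)/C=C(C)/C=C/C=C(C)C | intermediate
5 | ethyl (2E,4E,6E)-3,7-dimethyl-8-oxoocta-2,4,6-trienoate | CCOC(=O)/C=C(C)/C=C/C=C(C)/C=O | intermediate
6 | 4-bromo-2-methylbut-1-ene | C=C(C)CCBr | starting material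
7 | (3-methylbut-3-en-1-yl)magnesium bromide | C=C(C)CC[Mg]Br | intermediate
8 | bis(3-methylbut-3-en-1-yl)zinc | C=C(C)CC[Zn]CCC(C)=C | intermediate
9 | ethyl (2E,4E,6E,8S)-8-hydroxy-3,7,11-trimethyldodeca-2,4,6,11-tetraenoate | CCOC(=O)/C=C(C)/C=C/C=C(C)/[C@@H](O)CCC(C)=C | intermediate
10 | ethyl (2E,4E)-3-methyl-5-[(1S,6R)-2,2,6-trimethyl-5-oxocyclohexyl]penta-2,4-dienoate (cis epimer) | CCOC(=O)/C=C(C)/C=C/[C@H]1[C@@H](C)C(=O)CCC1(C)C | intermediate
11 | ethyl (2E,4E)-3-methyl-5-[(1S,6S)-2,2,6-trimethyl-5-oxocyclohexyl]penta-2,4-dienoate (trans) | CCOC(=O)/C=C(C)/C=C/[C@H]1[C@H](C)C(=O)CCC1(C)C | intermediate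
12 | (2E,4E)-5-[(1S,5S,6S)-5-hydroxy-2,2,6-trimethylcyclohexyl]-3-methylpenta-2,4-dien-1-ol | OC/C=C(C)/C=C/[C@H]1[C@H](C)[C@@H](O)CCC1(C)C | intermediate
13 | [(2E,4E)-5-[(1S,5S,6S)-5-hydroxy-2,2,6-trimethylcyclohexyl]-3-methylpenta-2,4-dien-1-yl]triphenylphosphonium bromide | [Br-].c1ccccc1[P+](c1ccccc1)(c1ccccc1)C/C=C(C)/C=C/[C@H]2[C@H](C)[C@@H](O)CCC2(C)C | intermediate
14 | (2E,4E,6E)-2,7-dimethylocta-2,4,6-trienedial | O=C/C(C)=C/C=C/C=C(C)/C=O | starting material
15 | triphenylphosphonium ylide of 13 | c1ccccc1[P+](c1ccccc1)(c1ccccc1)[CH-]/C=C(C)/C=C/[C@H]2[C@H](C)[C@@H](O)CCC2(C)C | intermediate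
16 | (2E,4E,6E,8E,10E,12E)-13-[(1S,5S,6S)-5-hydroxy-2,2,6-trimethylcyclohexyl]-2,7,11-trimethyltrideca-2,4,6,8,10,12-hexaenal | O=C/C(C)=C/C=C/C=C(C)/C=C/C=C(C)/C=C/[C@H]1[C@H](C)[C@@H](O)CCC1(C)C | intermediate
17 | (11Z)-isomer of 18 | CC(/C=C\C=C(C)\C=C\[C@H]1[C@H](C)[C@@H](O)CCC1(C)C)=C\C=C\C=C(C)\C=C\C=C(C)\C=C\[C@H]1[C@H](C)[C@@H](O)CCC1(C)C | intermediate
18 | (4S,5S,6S,4'S,5'S,6'S)-5,6,5',6'-tetrahydro-β,β-carotene-4,4'-diol, all-E | CC(/C=C/C=C(C)/C=C/[C@H]1[C@H](C)[C@@H](O)CCC1(C)C)=C\C=C\C=C(C)\C=C\C=C(C)\C=C\[C@H]1[C@H](C)[C@@H](O)CCC1(C)C | intermediate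
19 | (4S,5S,6S,5'S,6'S)-4-hydroxy-5,6,5',6'-tetrahydro-β,β-caroten-4'-one, all-E | CC(/C=C/C=C(C)/C=C/[C@H]1[C@H](C)[C@@H](O)CCC1(C)C)=C\C=C\C=C(C)\C=C\C=C(C)\C=C\[C@H]1[C@H](C)C(=O)CCC1(C)C | target

## Step count and risks

Total steps: 8. Longest linear sequence: 8 (1 → 4 → 5 → 9 → 11 → 12 → 13 → 18 → 19; 6 and 14 enter as side inputs).

**Step 4 (highest risk).** The C1 cation can be captured by the C8 oxygen to give a 2,2-dimethyltetrahydrofuran (expected to reopen under SnCl4, but not certain). The allylic C8–O bond may ionise, the 2E bond may scramble, and the C8-to-C6 relay may be incomplete. If the relay has the opposite sense, the (1S,2S) ligand in step 3 supplies the other carbinol. Fallback, from 9 back to 11: mask the carbinol and make the cation by halide abstraction instead of protonation. TIPSOTf/2,6-lutidine converts 9 into ethyl (2E,4E,6E,8S)-3,7,11-trimethyl-8-[(triisopropylsilyl)oxy]dodeca-2,4,6,11-tetraenoate F1. Dry HCl in CH2Cl2 at −78 °C adds across the isopropenyl group to give ethyl (2E,4E,6E,8S)-11-chloro-3,7,11-trimethyl-8-[(triisopropylsilyl)oxy]dodeca-2,4,6-trienoate F2. AgBF4 in CH2Cl2 at −78 °C removes chloride; the same C1 cation, which the bulky silyl ether cannot trap, closes onto C6, the C8 hydride shifts, and the silyloxocarbenium ion loses its silyl group to fluoride. pTsOH equilibration of C5 then gives 11.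

**Step 2.** SeO2 oxidation of a conjugated trienoate may give low yield, over-oxidation or E/Z loss. Fallback, from 6 (as zinc reagent 8) and 2 back to 9, with no allylic oxidation: 8 is added under the step 3 catalyst to commercial (E)-4-acetoxy-2-methylbut-2-enal to give (2E,4S)-4-hydroxy-3,7-dimethylocta-2,7-dien-1-yl acetate F3. K2CO3/MeOH gives (2E,4S)-3,7-dimethylocta-2,7-diene-1,4-diol F4. TEMPO/PhI(OAc)2 oxidises only the primary allylic alcohol to (2E,4S)-4-hydroxy-3,7-dimethylocta-2,7-dienal F5. Olefination of F5 with two equivalents of lithiated phosphonate 3 gives 9, bypassing 4 and 5.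

**Step 8.** The mono-oxidation is statistical: conversion per pass is limited, the diol must be recycled, and the C40 polyene may suffer under the oxidant. Fallback, from 13 and 14 to 19, bypassing 18 and the statistical step: differentiate the two ends at the C25 stage instead. Wittig reaction of 13 with three equivalents of 14 (NaOMe, CH2Cl2/MeOH, 0 → 25 °C; then heptane, 90 °C) stops at the C25 hydroxy aldehyde 16, which is isolated, because its aldehyde is less electrophilic than that of the dialdehyde. Dess–Martin periodinane (1.2 equiv, NaHCO3, CH2Cl2) oxidises its single hydroxyl completely to (2E,4E,6E,8E,10E,12E)-2,7,11-trimethyl-13-[(1S,6S)-2,2,6-trimethyl-5-oxocyclohexyl]trideca-2,4,6,8,10,12-hexaenal F6. Wittig reaction of F6 with a second portion of 13 (1,2-epoxybutane, EtOH, 80 °C), which reacts at the aldehyde and not at the hindered ring ketone, gives 19 directly.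

## Further compounds

F1 | step 4 | ethyl (2E,4E,6E,8S)-3,7,11-trimethyl-8-[(triisopropylsilyl)oxy]dodeca-2,4,6,11-tetraenoate | CCOC(=O)/C=C(C)/C=C/C=C(C)/[C@@H](O[Si](C(C)C)(C(C)C)C(C)C)CCC(C)=C
F2 | step 4 | ethyl (2E,4E,6E,8S)-11-chloro-3,7,11-trimethyl-8-[(triisopropylsilyl)oxy]dodeca-2,4,6-trienoate | CCOC(=O)/C=C(C)/C=C/C=C(C)/[C@@H](O[Si](C(C)C)(C(C)C)C(C)C)CCC(C)(C)Cl
F3 | step 2 | (2E,4S)-4-hydroxy-3,7-dimethylocta-2,7-dien-1-yl acetate | CC(=O)OC/C=C(C)/[C@@H](O)CCC(C)=C
F4 | step 2 | (2E,4S)-3,7-dimethylocta-2,7-diene-1,4-diol | OC/C=C(C)/[C@@H](O)CCC(C)=C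
F5 | step 2 | (2E,4S)-4-hydroxy-3,7-dimethylocta-2,7-dienal | O=C/C=C(C)/[C@@H](O)CCC(C)=C
F6 | step 8 | (2E,4E,6E,8E,10E,12E)-2,7,11-trimethyl-13-[(1S,6S)-2,2,6-trimethyl-5-oxocyclohexyl]trideca-2,4,6,8,10,12-hexaenal | O=C/C(C)=C/C=C/C=C(C)/C=C/C=C(C)/C=C/[C@H]1[C@H](C)C(=O)CCC1(C)C
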